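**Retrosynthetic overview**
1. Target 30 ⇒ O‑sulfation and one fluoride deprotection ⇒ dienoate 27 ⇒ vinylogous HWE of decalin aldehyde 22 with C4 phosphonate 25.
2. 22 ⇒ intramolecular Diels–Alder (IMDA) of open‑chain tetraenal 21, which forms C6–C15 and C7–C12 and closes both six‑membered rings in one step.
3. 21 ⇒ sp2–sp2 Stille union at C13–C14 of C10 (Z)‑iodoalkene enal 12 with C7 dienylstannane 20.
4. 12 ⇒ pent‑4‑yn‑1‑ol, (E)‑but‑2‑ene (anti‑crotylation sets C8/C9) and crotonaldehyde (cross‑metathesis).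
5. 20 ⇒ tiglic aldehyde (Corey–Fuchs/MeI, hydrozirconation); 25 ⇒ 4‑bromocrotonic acid.

Assumption: the target is isolated in the fully protonated form drawn (free CO2H and OSO3H). Polyketide numbering is used in the text: C1 = CO2H, C6/C7/C12/C15 = ring‑A sp3 carbons, C8 = CHMe, C9 = CH–O, C18 = end of the butenyl group.

**Step 1**
Reactants: 1 pent-4-yn-1-ol
Product: 2 5-iodopent-4-yn-1-ol
Conditions: NIS (1.1 equiv), AgNO3 (10 mol %), acetone, rt, dark
Reagents that add atoms: N-iodosuccinimide, O=C1CCC(=O)N1I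
Why: Ag(I)-catalysed electrophilic iodination of the terminal alkyne C–H (via the silver acetylide) leaves the free alcohol untouched.

**Step 2**
Reactants: 2 5-iodopent-4-yn-1-ol
Product: 3 (Z)-5-iodopent-4-en-1-ol
Conditions: 2-nitrobenzenesulfonylhydrazide (NBSH), Et3N, THF/i-PrOH, rt
Reagents that add atoms: none
Why: In this diimide reduction the concerted syn transfer of H2 to the iodoalkyne gives only the (Z)-iodoalkene, with no C–I hydrogenolysis.

**Step 3**
Reactants: 3 (Z)-5-iodopent-4-en-1-ol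
Product: 4 (Z)-5-iodopent-4-enal
Conditions: PhI(OAc)2 (1.1 equiv), TEMPO (10 mol %), CH2Cl2, rt
Reagents that add atoms: none
Why: The TEMPO/BAIB oxoammonium oxidation stops at the aldehyde, and its near-neutral medium does not isomerise the Z-iodoalkene.

**Step 4**
Reactants: 4 (Z)-5-iodopent-4-enal; 5 (E)-but-2-ene
Product: 9 (3R,4S,7Z)-8-iodo-3-methylocta-1,7-dien-4-ol, via crotylpotassium 6 (not isolated), via crotylborane 7 (not isolated), via borinate 8 (not isolated)
Conditions: 5, n-BuLi, KOt-Bu, THF, −78 → −45 °C; (+)-Ipc2BOMe [from (−)-α-pinene], −78 °C; BF3·OEt2; 4, −78 °C; then NaOH, H2O2, rt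
Reagents that add atoms: none
Why: In this Brown asymmetric crotylboration the (E)-crotylborane reacts through a closed Zimmerman–Traxler chair (E → anti), and the Ipc groups from (−)-α-pinene direct attack to the Re face of 4, setting C8 (R) and C9 (S).

**Step 5**
Reactants: 9 (3R,4S,7Z)-8-iodo-3-methylocta-1,7-dien-4-ol
Product: 10 tert-butyl{[(3R,4S,7Z)-8-iodo-3-methylocta-1,7-dien-4-yl]oxy}dimethylsilane
Conditions: TBSOTf (1.3 equiv), 2,6-lutidine, CH2Cl2, 0 °C
Reagents that add atoms: tert-butyldimethylsilyl triflate, CC(C)(C)[Si](C)(C)OS(=O)(=O)C(F)(F)F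
Why: Silylation with the reactive triflate protects the hindered secondary alcohol without touching either stereocentre, and it supplies the bulky group that later biases the cycloaddition.

**Step 6**
Reactants: 10 TBS ether; 11 (E)-but-2-enal (crotonaldehyde)
Product: 12 (2E,4R,5S,8Z)-5-[(tert-butyldimethylsilyl)oxy]-9-iodo-4-methylnona-2,8-dienal
Conditions: Hoveyda–Grubbs II (5 mol %), 11 (5 equiv), CH2Cl2, 40 °C
Reagents that add atoms: none
Why: Olefin cross-metathesis of the terminal vinyl group with an electron-poor partner gives the (E)-enal under thermodynamic control, while the 1,2-disubstituted Z-iodoalkene stays a spectator.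

**Step 7**
Reactants: 13 (E)-2-methylbut-2-enal (tiglic aldehyde)
Product: 14 (3E)-1,1-dibromo-3-methylpenta-1,3-diene
Conditions: CBr4 (2 equiv), PPh3 (4 equiv), CH2Cl2, 0 °C
Reagents that add atoms: carbon tetrabromide, BrC(Br)(Br)Br
Why: The Corey–Fuchs (Ramirez) dibromo-olefination adds C14 and leaves the trisubstituted E-alkene of tiglic aldehyde (C16=C17) untouched.

**Step 8**
Reactants: 14 (3E)-1,1-dibromo-3-methylpenta-1,3-diene
Product: 16 (2E)-3-methylhex-2-en-4-yne, via lithium acetylide 15 (not isolated)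
Conditions: n-BuLi (2.1 equiv), THF, −78 °C; MeI, −78 °C → rt
Reagents that add atoms: iodomethane, CI
Why: In the second stage of the Corey–Fuchs sequence, Br/Li exchange, Fritsch–Buttenberg–Wiechell rearrangement and deprotonation give the acetylide, which MeI methylates much faster than the BuBr formed alongside.

**Step 9**
Reactants: 16 (2E)-3-methylhex-2-en-4-yne
Product: 18 (2E,4E)-2-iodo-4-methylhexa-2,4-diene, via dienylzirconocene 17 (not isolated)
Conditions: Cp2ZrHCl (1.6 equiv), THF, 50 °C; I2, −78 → 0 °C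
Reagents that add atoms: iodine, II
Why: Schwartz hydrozirconation adds H–Zr syn, excess reagent equilibrates Zr to the less hindered methyl-bearing carbon, and iodinolysis with retention gives the E-trisubstituted iodide (C16 trans to I).

**Step 10**
Reactants: 18 (2E,4E)-2-iodo-4-methylhexa-2,4-diene
Product: 20 tributyl[(2E,4E)-4-methylhexa-2,4-dien-2-yl]stannane, via dienyllithium 19 (not isolated)
Conditions: t-BuLi (2.1 equiv), Et2O, −78 °C; Bu3SnCl, −78 °C → rt
Reagents that add atoms: tributyltin chloride, CCCC[Sn](Cl)(CCCC)CCCC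
Why: Iodine–lithium exchange and stannylation of a configurationally stable alkenyllithium both proceed with retention of alkene geometry.

**Step 11**
Reactants: 12 (Z)-iodoalkene enal; 20 dienylstannane
Product: 21 (2E,4R,5S,8Z,10E,12E)-5-[(tert-butyldimethylsilyl)oxy]-4,10,12-trimethyltetradeca-2,8,10,12-tetraenal
Conditions: Pd(PPh3)4 (10 mol %), CuTC (1.5 equiv), [NBu4][Ph2PO2] (1.5 equiv), DMF, rt
Reagents that add atoms: none
Why: This copper-assisted Stille cross-coupling forms C13–C14 with retention at both sp2 partners under neutral room-temperature conditions that tolerate the enal, the TBS ether and the Z-diene.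

**Step 12**
Reactants: 21 tetraenal
Product: 22 (1S,2R,4aS,7S,8R,8aS)-2-[(2E)-but-2-en-2-yl]-7-[(tert-butyldimethylsilyl)oxy]-3,8-dimethyl-1,2,4a,5,6,7,8,8a-octahydronaphthalene-1-carbaldehyde (cis-fused; CHO, butenyl, 8-Me and 7-OTBS all lie on the face of the two ring-fusion hydrogens)
Conditions: Me2AlCl (1.5 equiv), CH2Cl2 (5 mM), −78 → −10 °C; then H2O
Reagents that add atoms: none
Why: In this Lewis-acid-promoted type-1 IMDA a tether on the Z terminus of the diene can reach only the cis-fused transition state with the complexed CHO endo, so the 6E, 12Z and 14E geometries fix C6, C7, C12 and C15 relative to one another, and the chair-like tether with OTBS equatorial and C8–H eclipsing the enal (the other face puts OTBS 1,3-diaxial to C6) fixes them relative to C8/C9.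

**Step 13**
Reactants: 23 (E)-4-bromobut-2-enoic acid
Product: 24 2-(trimethylsilyl)ethyl (E)-4-bromobut-2-enoate
Conditions: TMSCH2CH2OH, DCC, DMAP (5 mol %), CH2Cl2, 0 °C → rt
Reagents that add atoms: 2-(trimethylsilyl)ethanol, C[Si](C)(C)CCO
Why: Steglich esterification installs a fluoride-labile ester under mild conditions that spare the allylic bromide and the E-alkene.

**Step 14**
Reactants: 24 2-(trimethylsilyl)ethyl (E)-4-bromobut-2-enoate
Product: 25 2-(trimethylsilyl)ethyl (E)-4-(diethoxyphosphoryl)but-2-enoate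
Conditions: P(OEt)3, neat, 120 °C
Reagents that add atoms: triethyl phosphite, CCOP(OCC)OCC
Why: The Michaelis–Arbuzov reaction of the primary allylic bromide proceeds by SN2 attack followed by dealkylation, with loss of EtBr.

**Step 15**
Reactants: 22 decalin aldehyde; 25 phosphonate
Product: 27 2-(trimethylsilyl)ethyl (2E,4E)-5-{(1S,2R,4aS,7S,8R,8aR)-2-[(2E)-but-2-en-2-yl]-7-[(tert-butyldimethylsilyl)oxy]-3,8-dimethyl-1,2,4a,5,6,7,8,8a-octahydronaphthalen-1-yl}penta-2,4-dienoate, via lithiophosphonate 26 (not isolated)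
Conditions: 25, LiHMDS, THF, −78 °C; 22, −78 → 0 °C
Reagents that add atoms: none
Why: In this vinylogous Horner–Wadsworth–Emmons olefination the soft, weakly basic phosphonocrotonate anion adds to the aldehyde faster than it enolises it, so C6 is preserved, and reversible addition gives the new C4=C5 bond E.

**Step 16**
Reactants: 27 TMSE dienoate TBS ether
Product: 28 (2E,4E)-5-{(1S,2R,4aS,7S,8R,8aR)-2-[(2E)-but-2-en-2-yl]-7-hydroxy-3,8-dimethyl-1,2,4a,5,6,7,8,8a-octahydronaphthalen-1-yl}penta-2,4-dienoic acid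
Conditions: TBAF (6 equiv), THF, rt → 40 °C; 1 M HCl to pH 3
Reagents that add atoms: none
Why: Fluoride cleaves the Si–O bond of the TBS ether and triggers β-fragmentation of the TMSE ester in the same flask, and no stereocentre is involved.

**Step 17**
Reactants: 28 hydroxy acid
Product: 30 target hydrogen sulfate CNP0450810.2, via pyridinium sulfate 29 (not isolated)
Conditions: SO3·pyridine (4 equiv), DMF, 0 °C → rt; H2O; Dowex 50WX8 (H+), MeOH/H2O, 0 °C; C18 chromatography
Reagents that add atoms: sulfur trioxide–pyridine complex, [O-]S(=O)(=O)[n+]1ccccc1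
Why: O-sulfation of the only alcohol occurs with retention at C9 because the C–O bond is untouched, any acyl sulfate formed at the acid is hydrolysed on adding water (as in direct sulfation of free bile acids), and cation exchange gives the protonated form.

**Compound list**
1 | pent-4-yn-1-ol | C#CCCCO | starting material
2 | 5-iodopent-4-yn-1-ol | IC#CCCCO | intermediate
3 | (Z)-5-iodopent-4-en-1-ol | I/C=C\CCCO | intermediate
4 | (Z)-5-iodopent-4-enal | I/C=C\CCC=O | intermediate
5 | (E)-but-2-ene | C/C=C/C | starting material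
6 | (E)-crotylpotassium (not isolated) | C/C=C/[CH2-].[K+] | intermediate
7 | (E)-crotylbis(isopinocampheyl)borane, Ipc from (−)-α-pinene (not isolated) | C/C=C/CB([C@H]1C[C@H]2C[C@@H]([C@@H]1C)C2(C)C)[C@H]1C[C@H]2C[C@@H]([C@@H]1C)C2(C)C | intermediate
8 | bis(isopinocampheyl)borinate of 9 (not isolated) | I/C=C\CC[C@H](OB([C@H]1C[C@H]2C[C@@H]([C@@H]1C)C2(C)C)[C@H]1C[C@H]2C[C@@H]([C@@H]1C)C2(C)C)[C@H](C)C=C | intermediate
9 | (3R,4S,7Z)-8-iodo-3-methylocta-1,7-dien-4-ol | I/C=C\CC[C@H](O)[C@H](C)C=C | intermediate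
10 | tert-butyl{[(3R,4S,7Z)-8-iodo-3-methylocta-1,7-dien-4-yl]oxy}dimethylsilane | I/C=C\CC[C@H](O[Si](C)(C)C(C)(C)C)[C@H](C)C=C | intermediate
11 | (E)-but-2-enal | C/C=C/C=O | starting material
12 | (2E,4R,5S,8Z)-5-(TBSO)-9-iodo-4-methylnona-2,8-dienal | I/C=C\CC[C@H](O[Si](C)(C)C(C)(C)C)[C@H](C)/C=C/C=O | intermediate
13 | (E)-2-methylbut-2-enal | C/C=C(\C)C=O | starting material
14 | (3E)-1,1-dibromo-3-methylpenta-1,3-diene | C/C=C(\C)C=C(Br)Br | intermediate
15 | lithium (E)-3-methylpent-3-en-1-ynide (not isolated) | C/C=C(\C)C#C[Li] | intermediate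
16 | (2E)-3-methylhex-2-en-4-yne | C/C=C(\C)C#CC | intermediate
17 | chloro[(2E,4E)-4-methylhexa-2,4-dien-2-yl]zirconocene (not isolated) | C/C=C(\C)/C=C(\C)[Zr](Cl)(C1C=CC=C1)C1C=CC=C1 | intermediate
18 | (2E,4E)-2-iodo-4-methylhexa-2,4-diene | C/C=C(\C)/C=C(\C)I | intermediate
19 | 4-methylhexa-2,4-dien-2-yllithium, geometry of 18 retained (not isolated) | C/C=C(\C)/C=C(\C)[Li] | intermediate
20 | tributyl[(2E,4E)-4-methylhexa-2,4-dien-2-yl]stannane | C/C=C(\C)/C=C(\C)[Sn](CCCC)(CCCC)CCCC | intermediate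
21 | (2E,4R,5S,8Z,10E,12E)-5-(TBSO)-4,10,12-trimethyltetradeca-2,8,10,12-tetraenal | C/C=C(\C)/C=C(\C)/C=C\CC[C@H](O[Si](C)(C)C(C)(C)C)[C@H](C)/C=C/C=O | intermediate
22 | (1S,2R,4aS,7S,8R,8aS)-2-[(2E)-but-2-en-2-yl]-7-(TBSO)-3,8-dimethyl-1,2,4a,5,6,7,8,8a-octahydronaphthalene-1-carbaldehyde | C/C=C(\C)[C@@H]1C(C)=C[C@H]2CC[C@H](O[Si](C)(C)C(C)(C)C)[C@H](C)[C@H]2[C@@H]1C=O | intermediate
23 | (E)-4-bromobut-2-enoic acid | OC(=O)/C=C/CBr | starting material
24 | 2-(trimethylsilyl)ethyl (E)-4-bromobut-2-enoate | C[Si](C)(C)CCOC(=O)/C=C/CBr | intermediate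
25 | 2-(trimethylsilyl)ethyl (E)-4-(diethoxyphosphoryl)but-2-enoate | CCOP(=O)(OCC)C/C=C/C(=O)OCC[Si](C)(C)C | intermediate
26 | lithium salt of 25 (not isolated) | CCOP(=O)(OCC)[CH-]/C=C/C(=O)OCC[Si](C)(C)C.[Li+] | intermediate
27 | TMSE (2E,4E)-5-[(1S,2R,4aS,7S,8R,8aR)-decalinyl]penta-2,4-dienoate, 7-OTBS | C/C=C(\C)[C@@H]1C(C)=C[C@H]2CC[C@H](O[Si](C)(C)C(C)(C)C)[C@H](C)[C@H]2[C@@H]1/C=C/C=C/C(=O)OCC[Si](C)(C)C | intermediate
28 | 7-hydroxy dienoic acid (desulfo target) | C/C=C(\C)[C@@H]1C(C)=C[C@H]2CC[C@H](O)[C@H](C)[C@H]2[C@@H]1/C=C/C=C/C(=O)O | intermediate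
29 | pyridinium salt of the 7-sulfate (not isolated) | C/C=C(\C)[C@@H]1C(C)=C[C@H]2CC[C@H](OS(=O)(=O)[O-])[C@H](C)[C@H]2[C@@H]1/C=C/C=C/C(=O)O.c1cc[nH+]cc1 | intermediate
30 | (2E,4E)-5-{(1S,2R,4aS,7S,8R,8aR)-2-[(2E)-but-2-en-2-yl]-3,8-dimethyl-7-(sulfooxy)-1,2,4a,5,6,7,8,8a-octahydronaphthalen-1-yl}penta-2,4-dienoic acid | C/C=C(\C)[C@@H]1C(C)=C[C@H]2CC[C@H](OS(=O)(=O)O)[C@H](C)[C@H]2[C@@H]1/C=C/C=C/C(=O)O | target

**Total step count:** 17
**Longest linear sequence:** 11 (steps 1–6, 11, 12, 15, 16, 17)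

**Three steps most likely to fail**

Step 12 (IMDA of the Z-diene). The risks are sluggish cyclisation, Lewis-acid-induced Z→E isomerisation of the triene, and only moderate facial selectivity. The fallback inverts chain extension and cycloaddition and sets out from tetraenal 21. Olefination of 21 with lithiophosphonate 26 (from 25, LiHMDS, THF, −78 → 0 °C) gives the open-chain 2-(trimethylsilyl)ethyl (2E,4E,6E,8R,9S,12Z,14E,16E)-9-(TBSO)-8,14,16-trimethyloctadeca-2,4,6,12,14,16-hexaenoate F1. The distal C6=C7 bond of its trienoate then acts as dienophile in a purely thermal, acid-free IMDA (toluene, BHT, 130 °C, sealed tube). The geometric constraints and the chair preference are the same as in step 12. This delivers 27 directly, where the route is rejoined, so steps 12 and 15 are both replaced.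

Step 11 (Stille coupling of an α-methyl-substituted dienylstannane). The risks are slow transmetalation, protodestannylation, homocoupling and cine-substitution. The fallback changes the nucleophile to boron and sets out from dienyl iodide 18. Iodine–lithium exchange (t-BuLi, Et2O, −78 °C) and trapping with i-PrOBpin give the pinacol (4-methylhexa-2,4-dien-2-yl)boronate with boron trans to C4, F2. Suzuki–Miyaura coupling of this boronate with iodide 12 (Pd(dppf)Cl2, K3PO4, DMF/H2O, rt) comes back to the route at 21.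

Step 15 (HWE on a hindered, epimerisable aldehyde whose CHO is cis to the butenyl group). The risks are epimerisation at C6 and low conversion. The fallback builds the dienoate without any base at the aldehyde stage and sets out from 22. Takai olefination (CrCl2, CHI3, THF, 0 °C) gives the (E)-2-iodovinyl decalin F3. A Jeffery-type Heck reaction (Pd(OAc)2, K2CO3, Bu4NCl, DMF, rt → 40 °C) then couples it with 2-(trimethylsilyl)ethyl acrylate F4, made from acryloyl chloride, TMSCH2CH2OH and Et3N. This gives the (2E,4E)-dienoate and comes back to the route at 27.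

**Further compounds**
F1 | step 12 | 2-(trimethylsilyl)ethyl (2E,4E,6E,8R,9S,12Z,14E,16E)-9-(TBSO)-8,14,16-trimethyloctadeca-2,4,6,12,14,16-hexaenoate | C/C=C(\C)/C=C(\C)/C=C\CC[C@H](O[Si](C)(C)C(C)(C)C)[C@H](C)/C=C/C=C/C=C/C(=O)OCC[Si](C)(C)C
F2 | step 11 | 4,4,5,5-tetramethyl-2-[(2Z,4E)-4-methylhexa-2,4-dien-2-yl]-1,3,2-dioxaborolane (B trans to C4) | C/C=C(\C)/C=C(\C)B1OC(C)(C)C(C)(C)O1
F3 | step 15 | (E)-2-iodovinyl decalin, 7-OTBS | C/C=C(\C)[C@@H]1C(C)=C[C@H]2CC[C@H](O[Si](C)(C)C(C)(C)C)[C@H](C)[C@H]2[C@@H]1/C=C/I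
F4 | step 15 | 2-(trimethylsilyl)ethyl acrylate | C=CC(=O)OCC[Si](C)(C)C
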